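# Proposed synthesis of CNP0257325.1 (compound 28) by cyclobutenone–siloxyalkyne benzannulation

## The problem

Compound 28 is a (2S)-flavanone in which every carbon of ring A (C4a, C5, C6, C7, C8, C8a) is substituted. Three oxygens in a 1,3,5 pattern (ring oxygen O1 on C8a, the chelated hydroxyl on C5, the hydroxyl on C7) alternate with three carbons: the acyl carbon C4 on C4a, a (2R)-2-hydroxy-3-methylbut-3-enyl chain on C6 and a prenyl group on C8. A synthesis must therefore tell three phloroglucinol oxygens and two similar five-carbon chains apart. In a symmetric acylphloroglucinol the C5 and C8a oxygens are equivalent, and whichever of them closes ring C decides which chain ends up on C6 and which on C8. The two stereocentres, C2 in ring C and C2'' in the C6 chain, are separated by the flat arene and cannot direct each other, so each needs its own reagent or catalyst control. C2 is labile: under base the flavanone opens by retro-oxa-Michael reaction to the 2'-hydroxychalcone and recloses without memory. Acid is no safer, because an ortho-prenylphenol cyclizes to a chroman and the secondary allylic alcohol next to the isopropenyl group ionizes; the three alkenes also exclude hydrogenolysis. The feature that allows a direct solution is the alternation itself. With hydrogen still on C4a, ring A is a phenol with the sequence OH (C8a), C (C8), O (C7), C (C6), O (C5), H (C4a), which is the pattern produced when a 2-alkyl-3-silyloxycyclobutenone and a 1-silyloxyalkyne are joined, each oxygen arriving in a different state.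

## Retrosynthesis

**28 from 27.** Only O–Si bonds are cut. All four hydroxyls are carried as silyl ethers (aryl TIPS on O5 and O7, aryl TBS on O4', alkyl TBS on O2''), so the last step needs buffered fluoride and neither acid nor hydrogen. Acetal or benzyl protection would bring back exactly the conditions the target does not tolerate.

**27 from chromone 25 and boronic acid 26.** The C2–C1' bond is cut. The neighbouring cut at O1–C2 (oxa-Michael closure of a 2'-hydroxychalcone) forms the stereocentre in a reversible step and is poorly enantioselective for unactivated chalcones. The cut at C4–C4a needs a preformed chiral aryl ether on a crowded phenol. Chromone 25 has no stereocentre in ring C, and 26 is commercial. The forward reaction must be a catalyst-controlled 1,4-arylation that is fast enough on an electron-rich chromone and leaves three isolated alkenes alone.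

**25 from aldehyde 21 and ethynylmagnesium bromide 11, by way of 22.** The O1–C2 and C3–C4 bonds are cut. Because C8a–OH is the only free phenol in 21, ring C can close in one direction only. The alternative of first making a methyl ketone and adding a one-carbon unit costs a step more. The forward sequence asks for addition to a hindered salicylaldehyde without silyl migration and a mild oxidation that spares the phenol.

**21 from phenol 19.** The C4a–C4 bond is cut. C4a is the only unsubstituted ring position and lies ortho to the only free hydroxyl, so a phenoxide-directed formylation has no regiochemical choice. A Friedel–Crafts acylation would need Lewis acids that the silyl ethers and the prenyl group do not survive.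

**19 from cyclobutenone 9 and siloxyalkyne 14 (key disconnection).** The C8–C8a and C6–C7 bonds are cut, and the C8a–C4a bond of the four-membered ring is broken and re-formed. Against stepwise C-alkylation of a phloroglucinol, this cut brings every ring atom in with its substituent and leaves the future O1 as the only free hydroxyl. The reversed pairing (prenyl on the cyclobutenone, C6 chain on the alkyne) would free the C5 oxygen instead and was rejected for that reason. Both precursors are acyclic or monocyclic and carry at most one stereocentre. The forward reaction must be regioselective in the ketene–alkyne union and must proceed below the decomposition temperature of both partners.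

**9 from siloxyalkyne 7 and ketene 8; 7 from 5, 4, and finally methacrolein 1 and allenylboronate 2.** The four-membered ring is cut into its two two-carbon halves, which places the C6 chain on C2 and the silyloxy group on C3. The alkyne C–O bond of 7 is traced to oxidation of the terminal alkyne 5. The bond between C2'' and the propargylic carbon is cut to 1 and 2, so that C2'' is set by an asymmetric propargylation on a six-carbon fragment, before anything valuable is attached.

**14 from enyne 12; 12 from prenyl bromide 10 and 11.** The same alkyne oxidation is used, preceded by a copper-catalysed allyl–alkynyl coupling. Both branches thus rest on one method.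

## Roads not taken

**Alternative 1:** The cut is at C2''–O, made late on the finished flavanone. The substrate would be the tris-MOM (2S)-flavanone A1, carrying an (E)-4-hydroxy-3-methylbut-2-enyl chain on C6 and prenyl on C8. Ti(OiPr)4, D-(−)-diethyl tartrate and tert-butyl hydroperoxide would epoxidize only the allylic alcohol and give the (2''R,3''R)-epoxy alcohol A2. Iodination and zinc-induced reductive opening would then transpose A2 to the 1-en-3-ol of the target.
- Merits: the Sharpless epoxidation of trisubstituted (E)-allylic alcohols is among the most reliable enantioselective reactions, and the hydroxyl-directed oxidant ignores the C8 prenyl group. In certainty of the C2'' configuration this road is better than step 1 of the chosen plan, whose selectivity on a small α-branched enal has to be established.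
- Weak points: it solves only the side-chain stereocentre. A1 presupposes a ring A with two different chains in defined positions and a defined choice between the C5 and C8a oxygens, which is the unsolved part. C2 would have to survive titanium alkoxide, iodide, zinc and a final acidic MOM cleavage that also threatens the ortho-prenylphenol and the new allylic alcohol. Three to four steps follow the epoxidation.
- What the chosen plan sets against it: regiochemistry settled by construction and a fluoride-only deprotection.

**Alternative 2:** The cut is at C4–C4a. The precursor is the aryl bromide A3, with bromine on C4a and the C8a oxygen bound to an enantiopure (S)-3-aryl-3-oxypropanoic Weinreb amide. tert-Butyllithium would exchange the bromine, and the carbanion would acylate itself on the amide (Parham cyclization) to give the protected flavanone A4.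
- Merits: C2 is fixed before ring C exists, and the ring is closed irreversibly by C–C bond formation, so no chalcone equilibrium can erode it. In security of C2 this road is at least as good as a catalytic arylation of a crowded, untested chromone.
- Weak points: the aryl ether in A3 must be made on a phenol flanked by prenyl and bromine from a secondary, 4-alkoxybenzylic alcohol, where inversion competes with ionization and elimination. After the exchange, the β-aryloxy amide can expel the phenoxide by E1cB elimination. A pentasubstituted, differentially protected bromophenol is needed, so the ring A problem is only moved, and the MOM groups again require acid at the end.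
- What the chosen plan sets against it: a shorter sequence and a ring A that is differentiated without protecting-group manipulation.

**Alternative 3:** The cuts are at C3–C4 and O1–C2, made together. The salicylaldehyde A5 (formyl on C4a, free hydroxyl on C8a) would be ionized with trimethyl orthoformate and a chiral phosphoric acid to the 4-methoxy ortho-quinone methide A6. Cycloaddition with the styrene A7 would give the (2S)-2,4-cis-4-methoxyflavan A8, and the C4 ether would then be converted to the ketone.
- Merits: it is the most convergent construction of ring C, one step from an aldehyde of the same type as 21, against three steps (9 to 11) in the chosen plan, and it uses no organometallic reagent.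
- Weak points: face control over a cationic, very electron-rich quinone methide reacting with a simple styrene rests on ion pairing alone. The acidic medium endangers the MOM acetals and the silylated allylic carbinol. The C8 prenyl group sits next to the quinone methide oxygen and can capture it intramolecularly. C4 needs further redox adjustment next to the benzylic C2 ether.
- What the chosen plan sets against it: a stereo-determining step with a well-understood enantioface model and neutral conditions throughout.

Key step: step 7

## Route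

Remark: ketene 8 is taken as a commodity gas made on demand by pyrolysis of acetone. The sense of induction in steps 1 and 11 is assigned by analogy with the closest substrate classes and would be confirmed on 4 and 27; the mirror-image catalyst is the remedy if it is reversed.

Step 1
Reactants: 1 methacrolein; 2 allenylboronic acid pinacol ester
Product: 4 (R)-2-methylhex-1-en-5-yn-3-ol, via borate ester 3 (not isolated)
Conditions: (R)-3,3'-bis(2,4,6-triisopropylphenyl)-1,1'-binaphthyl-2,2'-diyl hydrogen phosphate [(R)-TRIP] (5 mol%), 4 Å MS, toluene, −30 °C; aq. NaHCO3 work-up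
Reagents that add atoms: none
Why: Chiral-phosphoric-acid-catalysed allenylboration (asymmetric propargylation) through a closed six-membered SE2′ transition state, which gives only the homopropargylic alcohol. The acid hydrogen-bonds to a boronate oxygen and, as with aryl and alkenyl aldehydes, (R)-TRIP is expected to direct addition to the Re face, which sets C2'' as (R). Borate 3 is hydrolysed on work-up.

Step 2
Reactants: 4 (R)-2-methylhex-1-en-5-yn-3-ol
Product: 5 (R)-tert-butyldimethyl[(2-methylhex-1-en-5-yn-3-yl)oxy]silane
Conditions: TBSCl, imidazole, DMF, 0 °C → rt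
Reagents that add atoms: tert-butyldimethylsilyl chloride, CC(C)(C)[Si](C)(C)Cl
Why: Standard silylation of a secondary allylic alcohol. The TBS ether tolerates the organolithium, thermal, Grignard and oxidation steps that follow and is removed by fluoride at the end.

Step 3
Reactants: 5 (R)-tert-butyldimethyl[(2-methylhex-1-en-5-yn-3-yl)oxy]silane
Product: 7 (R)-3-(tert-butyldimethylsilyloxy)-2-methyl-6-(triisopropylsilyloxy)hex-1-en-5-yne, via lithium ynolate 6 (not isolated)
Conditions: LiN(SiMe3)2, THF, −78 °C; t-BuOOLi (from t-BuOOH and LiN(SiMe3)2), −78 → 0 °C; TIPSOTf, −78 → 0 °C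
Reagents that add atoms: lithium tert-butyl peroxide, [Li+].[O-]OC(C)(C)C; triisopropylsilyl trifluoromethanesulfonate, CC(C)[Si](C(C)C)(C(C)C)OS(=O)(=O)C(F)(F)F
Why: Electrophilic oxygenation of the lithium acetylide by the lithium peroxide gives ynolate 6. The bulky silyl triflate reacts at oxygen, not carbon, which is the established preparation of isolable triisopropylsilyl ynol ethers.

Step 4
Reactants: 7 (R)-3-(tert-butyldimethylsilyloxy)-2-methyl-6-(triisopropylsilyloxy)hex-1-en-5-yne; 8 ketene
Product: 9 2-[(2R)-2-(tert-butyldimethylsilyloxy)-3-methylbut-3-enyl]-3-(triisopropylsilyloxy)cyclobut-2-enone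
Conditions: ketene gas stream, CH2Cl2, 0 °C → rt; rapid filtration through Et3N-deactivated silica
Reagents that add atoms: none
Why: Ketene–ynol ether [2+2] cycloaddition. The nucleophilic, chain-bearing alkyne carbon attacks the ketene carbonyl carbon and the silyloxy-bearing carbon bonds to the ketene CH2, which places the chain on C2 and the silyloxy group on C3. C2'' is not touched.

Step 5
Reactants: 10 prenyl bromide; 11 ethynylmagnesium bromide
Product: 12 5-methylhex-4-en-1-yne
Conditions: HC≡CMgBr (1.5 equiv), CuCl (5 mol%), THF, 0 → 40 °C; fractional distillation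
Reagents that add atoms: none
Why: Copper-catalysed allyl–alkynyl coupling. The alkynylcopper species attacks the unhindered primary terminus (SN2, not SN2′ at the tertiary carbon), and the excess of 11 suppresses double alkylation.

Step 6
Reactants: 12 5-methylhex-4-en-1-yne
Product: 14 5-methyl-1-(triisopropylsilyloxy)hex-4-en-1-yne, via lithium ynolate 13 (not isolated)
Conditions: LiN(SiMe3)2, THF, −78 °C; t-BuOOLi (from t-BuOOH and LiN(SiMe3)2), −78 → 0 °C; TIPSOTf, −78 → 0 °C
Reagents that add atoms: lithium tert-butyl peroxide, [Li+].[O-]OC(C)(C)C; triisopropylsilyl trifluoromethanesulfonate, CC(C)[Si](C(C)C)(C(C)C)OS(=O)(=O)C(F)(F)F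
Why: Same acetylide oxidation and O-silylation as in step 3. At −78 °C the amide base removes the alkyne proton, not the less acidic allylic–propargylic CH2, so the skipped enyne is not isomerized.

Step 7
Reactants: 9 2-[(2R)-2-(tert-butyldimethylsilyloxy)-3-methylbut-3-enyl]-3-(triisopropylsilyloxy)cyclobut-2-enone; 14 5-methyl-1-(triisopropylsilyloxy)hex-4-en-1-yne
Product: 19 2-(3-methylbut-2-enyl)-4-[(2R)-2-(tert-butyldimethylsilyloxy)-3-methylbut-3-enyl]-3,5-bis(triisopropylsilyloxy)phenol, via vinylketene 15 (not isolated), via 4-vinylcyclobutenone 16 (not isolated), via dienylketene 17 (not isolated), via cyclohexadienone 18 (not isolated)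
Conditions: toluene (0.5 M, degassed), 110 °C, sealed tube; 14 in 1.3-fold excess
Reagents that add atoms: none
Why: Danheiser benzannulation of a cyclobutenone with a siloxyalkyne, whose closest known examples are the unions of 2- and 3-substituted cyclobutenones with triisopropylsilyloxyalkynes to resorcinol monosilyl ethers. Thermal four-electron electrocyclic opening of 9 gives vinylketene 15. Its carbonyl carbon (future C8a) is attacked by the nucleophilic, prenyl-bearing carbon of 14 and its α-carbon (future C6) bonds to the silyloxy-bearing carbon (future C7); this regioselective [2+2] cycloaddition forms C8–C8a and C6–C7 and gives 16. A second four-electron opening gives dienylketene 17; only the isomer with ketene and silyloxyvinyl groups cis can close, and the other returns through 16. Six-electron electrocyclization joins C8a to C4a and closes ring A as cyclohexadienone 18, which tautomerizes irreversibly to phenol 19. No stereocentre is formed, and C2'' is a spectator that cannot epimerize under neutral thermolysis. The selectivity required is regiochemical and is secured by the polarization of the ynol ether, whose β-carbon is the nucleophile, matched with the electrophilic ketene carbon, so that prenyl lands next to the only free hydroxyl. The excess of 14 keeps the stationary concentration of 15 low and so limits ketene dimerization and acylation of the product phenol.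

Step 8
Reactants: 19 2-(3-methylbut-2-enyl)-4-[(2R)-2-(tert-butyldimethylsilyloxy)-3-methylbut-3-enyl]-3,5-bis(triisopropylsilyloxy)phenol
Product: 21 2-hydroxy-3-(3-methylbut-2-enyl)-5-[(2R)-2-(tert-butyldimethylsilyloxy)-3-methylbut-3-enyl]-4,6-bis(triisopropylsilyloxy)benzaldehyde, via benzylic alcohol 20 (not isolated)
Conditions: MgCl2, Et3N, (CH2O)n, MeCN, 80 °C; dilute citric acid work-up
Reagents that add atoms: paraformaldehyde (as formaldehyde), C=O
Why: Magnesium-mediated ortho-formylation (Casnati–Skattebøl type). The magnesium phenoxide delivers formaldehyde to C4a, the only free ring position and ortho to the free hydroxyl, and benzylic alkoxide 20 is oxidized in the flask by hydride transfer to a second formaldehyde. The weakly basic medium spares silyl ethers and alkenes.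

Step 9
Reactants: 21 2-hydroxy-3-(3-methylbut-2-enyl)-5-[(2R)-2-(tert-butyldimethylsilyloxy)-3-methylbut-3-enyl]-4,6-bis(triisopropylsilyloxy)benzaldehyde; 11 ethynylmagnesium bromide
Product: 22 2-(1-hydroxyprop-2-ynyl)-6-(3-methylbut-2-enyl)-4-[(2R)-2-(tert-butyldimethylsilyloxy)-3-methylbut-3-enyl]-3,5-bis(triisopropylsilyloxy)phenol (both carbinol epimers)
Conditions: HC≡CMgBr (3 equiv), THF, −78 → −20 °C; cold aq. NH4Cl; used crude
Reagents that add atoms: none
Why: Grignard 1,2-addition to a salicylaldehyde; the first equivalent forms the phenoxide and the next adds to the chelated aldehyde. The new carbinol centre is destroyed in step 10, and the low temperature and cold quench guard against 1,5-migration of the C5 silyl group to the magnesium alkoxide.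

Step 10
Reactants: 22 2-(1-hydroxyprop-2-ynyl)-6-(3-methylbut-2-enyl)-4-[(2R)-2-(tert-butyldimethylsilyloxy)-3-methylbut-3-enyl]-3,5-bis(triisopropylsilyloxy)phenol
Product: 25 8-(3-methylbut-2-enyl)-6-[(2R)-2-(tert-butyldimethylsilyloxy)-3-methylbut-3-enyl]-5,7-bis(triisopropylsilyloxy)-4H-chromen-4-one, via ynone 23 (not isolated), via enaminone 24 (not isolated)
Conditions: MnO2 (activated, excess), CH2Cl2, rt; filtration; Et2NH, EtOH, rt; AcOH, 40 °C
Reagents that add atoms: none
Why: MnO2 oxidizes the benzylic–propargylic alcohol to ynone 23, and conjugate addition of Et2NH gives enaminone 24, which excludes the 5-exo (aurone) pathway. Acid-promoted addition–elimination by the only free phenol then forms O1–C2 and expels the amine; this is the established alkynone–enaminone–chromone sequence.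

Step 11
Reactants: 25 8-(3-methylbut-2-enyl)-6-[(2R)-2-(tert-butyldimethylsilyloxy)-3-methylbut-3-enyl]-5,7-bis(triisopropylsilyloxy)-4H-chromen-4-one; 26 4-(tert-butyldimethylsilyloxy)phenylboronic acid
Product: 27 (2S)-2-[4-(tert-butyldimethylsilyloxy)phenyl]-6-[(2R)-2-(tert-butyldimethylsilyloxy)-3-methylbut-3-enyl]-8-(3-methylbut-2-enyl)-5,7-bis(triisopropylsilyloxy)chroman-4-one
Conditions: [Rh(OH)(cod)]2 (2.5 mol%), (S)-2,2'-bis[bis(3,4,5-trifluorophenyl)phosphino]-6,6'-dimethoxy-1,1'-biphenyl [(S)-MeO-F12-BIPHEP] (5.5 mol%), 26 (2 equiv), CH2Cl2/H2O 10:1, 30 °C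
Reagents that add atoms: none
Why: Rhodium-catalysed asymmetric 1,4-addition of an arylboronic acid to a chromone (Hayashi–Miyaura type): transmetalation to the rhodium hydroxide, enantioface-selective carbometalation of C2=C3, then protonolysis of the rhodium enolate. The electron-poor bisphosphine speeds addition to the sluggish chromone, and base-free conditions avoid retro-oxa-Michael opening. C2 is set by the ligand alone: (S)-biaryl bisphosphines give (S)-3-arylcyclohexanones, and the priority order O1 > aryl > C3 maps onto that model without change of descriptor, so the (S)-ligand should give (2S).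

Step 12
Reactants: 27 (2S)-2-[4-(tert-butyldimethylsilyloxy)phenyl]-6-[(2R)-2-(tert-butyldimethylsilyloxy)-3-methylbut-3-enyl]-8-(3-methylbut-2-enyl)-5,7-bis(triisopropylsilyloxy)chroman-4-one
Product: 28 (2S)-5,7-dihydroxy-6-[(2R)-2-hydroxy-3-methylbut-3-enyl]-2-(4-hydroxyphenyl)-8-(3-methylbut-2-enyl)chroman-4-one
Conditions: TBAF/AcOH (1:1, excess), THF, 0 → 35 °C
Reagents that add atoms: none
Why: Fluoride cleavage of all four silyl ethers; the aryl ethers fall quickly and the secondary allylic TBS ether sets the reaction time. The acetic acid buffer keeps the phenols protonated, so the flavanone does not open to the chalcone and C2 is preserved. No acid strong enough to ionize the allylic alcohol or cyclize the ortho-prenylphenol is present.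

## Compound list

1 | methacrolein (2-methylprop-2-enal) | C=C(C)C=O | starting material
2 | allenylboronic acid pinacol ester | C=C=CB1OC(C)(C)C(C)(C)O1 | starting material
3 | (R)-4,4,5,5-tetramethyl-2-[(2-methylhex-1-en-5-yn-3-yl)oxy]-1,3,2-dioxaborolane | C=C(C)[C@H](OB1OC(C)(C)C(C)(C)O1)CC#C | intermediate (not isolated)
4 | (R)-2-methylhex-1-en-5-yn-3-ol | C=C(C)[C@H](O)CC#C | intermediate
5 | (R)-tert-butyldimethyl[(2-methylhex-1-en-5-yn-3-yl)oxy]silane | C=C(C)[C@H](O[Si](C)(C)C(C)(C)C)CC#C | intermediate
6 | lithium (R)-4-(tert-butyldimethylsilyloxy)-5-methylhex-5-en-1-yn-1-olate | C=C(C)[C@H](O[Si](C)(C)C(C)(C)C)CC#C[O-].[Li+] | intermediate (not isolated)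
7 | (R)-3-(tert-butyldimethylsilyloxy)-2-methyl-6-(triisopropylsilyloxy)hex-1-en-5-yne | C=C(C)[C@H](O[Si](C)(C)C(C)(C)C)CC#CO[Si](C(C)C)(C(C)C)C(C)C | intermediate
8 | ketene (ethenone) | C=C=O | starting material (gas, made on demand from acetone)
9 | 2-[(2R)-2-(tert-butyldimethylsilyloxy)-3-methylbut-3-enyl]-3-(triisopropylsilyloxy)cyclobut-2-enone | O=C1CC(O[Si](C(C)C)(C(C)C)C(C)C)=C1C[C@@H](O[Si](C)(C)C(C)(C)C)C(C)=C | intermediate
10 | prenyl bromide (1-bromo-3-methylbut-2-ene) | CC(C)=CCBr | starting material
11 | ethynylmagnesium bromide | C#C[Mg]Br | starting material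
12 | 5-methylhex-4-en-1-yne | CC(C)=CCC#C | intermediate
13 | lithium 5-methylhex-4-en-1-yn-1-olate | CC(C)=CCC#C[O-].[Li+] | intermediate (not isolated)
14 | 5-methyl-1-(triisopropylsilyloxy)hex-4-en-1-yne | CC(C)=CCC#CO[Si](C(C)C)(C(C)C)C(C)C | intermediate
15 | 2-[(2R)-2-(tert-butyldimethylsilyloxy)-3-methylbut-3-enyl]-3-(triisopropylsilyloxy)buta-1,3-dien-1-one (vinylketene) | O=C=C(C[C@@H](O[Si](C)(C)C(C)(C)C)C(C)=C)C(=C)O[Si](C(C)C)(C(C)C)C(C)C | intermediate (not isolated)
16 | 2-(3-methylbut-2-enyl)-4-[(2R)-2-(tert-butyldimethylsilyloxy)-3-methylbut-3-enyl]-3-(triisopropylsilyloxy)-4-[1-(triisopropylsilyloxy)ethenyl]cyclobut-2-enone (C4 epimers) | O=C1C(CC=C(C)C)=C(O[Si](C(C)C)(C(C)C)C(C)C)C1(C[C@@H](O[Si](C)(C)C(C)(C)C)C(C)=C)C(=C)O[Si](C(C)C)(C(C)C)C(C)C | intermediate (not isolated)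
17 | 2-(3-methylbut-2-enyl)-4-[(2R)-2-(tert-butyldimethylsilyloxy)-3-methylbut-3-enyl]-3,5-bis(triisopropylsilyloxy)hexa-1,3,5-trien-1-one (dienylketene, ketene and silyloxyvinyl groups cis) | O=C=C(CC=C(C)C)/C(O[Si](C(C)C)(C(C)C)C(C)C)=C(/C[C@@H](O[Si](C)(C)C(C)(C)C)C(C)=C)C(=C)O[Si](C(C)C)(C(C)C)C(C)C | intermediate (not isolated)
18 | 2-(3-methylbut-2-enyl)-4-[(2R)-2-(tert-butyldimethylsilyloxy)-3-methylbut-3-enyl]-3,5-bis(triisopropylsilyloxy)cyclohexa-2,4-dien-1-one | O=C1CC(O[Si](C(C)C)(C(C)C)C(C)C)=C(C[C@@H](O[Si](C)(C)C(C)(C)C)C(C)=C)C(O[Si](C(C)C)(C(C)C)C(C)C)=C1CC=C(C)C | intermediate (not isolated)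
19 | 2-(3-methylbut-2-enyl)-4-[(2R)-2-(tert-butyldimethylsilyloxy)-3-methylbut-3-enyl]-3,5-bis(triisopropylsilyloxy)phenol | Oc1cc(O[Si](C(C)C)(C(C)C)C(C)C)c(C[C@@H](O[Si](C)(C)C(C)(C)C)C(C)=C)c(O[Si](C(C)C)(C(C)C)C(C)C)c1CC=C(C)C | intermediate
20 | 2-(hydroxymethyl)-6-(3-methylbut-2-enyl)-4-[(2R)-2-(tert-butyldimethylsilyloxy)-3-methylbut-3-enyl]-3,5-bis(triisopropylsilyloxy)phenol | OCc1c(O)c(CC=C(C)C)c(O[Si](C(C)C)(C(C)C)C(C)C)c(C[C@@H](O[Si](C)(C)C(C)(C)C)C(C)=C)c1O[Si](C(C)C)(C(C)C)C(C)C | intermediate (not isolated)
21 | 2-hydroxy-3-(3-methylbut-2-enyl)-5-[(2R)-2-(tert-butyldimethylsilyloxy)-3-methylbut-3-enyl]-4,6-bis(triisopropylsilyloxy)benzaldehyde | O=Cc1c(O)c(CC=C(C)C)c(O[Si](C(C)C)(C(C)C)C(C)C)c(C[C@@H](O[Si](C)(C)C(C)(C)C)C(C)=C)c1O[Si](C(C)C)(C(C)C)C(C)C | intermediate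
22 | 2-(1-hydroxyprop-2-ynyl)-6-(3-methylbut-2-enyl)-4-[(2R)-2-(tert-butyldimethylsilyloxy)-3-methylbut-3-enyl]-3,5-bis(triisopropylsilyloxy)phenol (carbinol epimers) | C#CC(O)c1c(O)c(CC=C(C)C)c(O[Si](C(C)C)(C(C)C)C(C)C)c(C[C@@H](O[Si](C)(C)C(C)(C)C)C(C)=C)c1O[Si](C(C)C)(C(C)C)C(C)C | intermediate
23 | 1-{2-hydroxy-3-(3-methylbut-2-enyl)-5-[(2R)-2-(tert-butyldimethylsilyloxy)-3-methylbut-3-enyl]-4,6-bis(triisopropylsilyloxy)phenyl}prop-2-yn-1-one | C#CC(=O)c1c(O)c(CC=C(C)C)c(O[Si](C(C)C)(C(C)C)C(C)C)c(C[C@@H](O[Si](C)(C)C(C)(C)C)C(C)=C)c1O[Si](C(C)C)(C(C)C)C(C)C | intermediate (not isolated)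
24 | (E)-3-(diethylamino)-1-{2-hydroxy-3-(3-methylbut-2-enyl)-5-[(2R)-2-(tert-butyldimethylsilyloxy)-3-methylbut-3-enyl]-4,6-bis(triisopropylsilyloxy)phenyl}prop-2-en-1-one | CCN(CC)/C=C/C(=O)c1c(O)c(CC=C(C)C)c(O[Si](C(C)C)(C(C)C)C(C)C)c(C[C@@H](O[Si](C)(C)C(C)(C)C)C(C)=C)c1O[Si](C(C)C)(C(C)C)C(C)C | intermediate (not isolated)
25 | 8-(3-methylbut-2-enyl)-6-[(2R)-2-(tert-butyldimethylsilyloxy)-3-methylbut-3-enyl]-5,7-bis(triisopropylsilyloxy)-4H-chromen-4-one | O=c1ccoc2c(CC=C(C)C)c(O[Si](C(C)C)(C(C)C)C(C)C)c(C[C@@H](O[Si](C)(C)C(C)(C)C)C(C)=C)c(O[Si](C(C)C)(C(C)C)C(C)C)c12 | intermediate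
26 | 4-(tert-butyldimethylsilyloxy)phenylboronic acid | OB(O)c1ccc(O[Si](C)(C)C(C)(C)C)cc1 | starting material
27 | (2S)-2-[4-(tert-butyldimethylsilyloxy)phenyl]-6-[(2R)-2-(tert-butyldimethylsilyloxy)-3-methylbut-3-enyl]-8-(3-methylbut-2-enyl)-5,7-bis(triisopropylsilyloxy)chroman-4-one | C=C(C)[C@H](O[Si](C)(C)C(C)(C)C)Cc1c(O[Si](C(C)C)(C(C)C)C(C)C)c(CC=C(C)C)c2c(c1O[Si](C(C)C)(C(C)C)C(C)C)C(=O)C[C@@H](c1ccc(O[Si](C)(C)C(C)(C)C)cc1)O2 | intermediate
28 | (2S)-5,7-dihydroxy-6-[(2R)-2-hydroxy-3-methylbut-3-enyl]-2-(4-hydroxyphenyl)-8-(3-methylbut-2-enyl)chroman-4-one | C=C(C)[C@H](O)Cc1c(O)c(CC=C(C)C)c2c(c1O)C(=O)C[C@@H](c1ccc(O)cc1)O2 | target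

## Step count and least certain steps

Total: 12 steps. Longest linear sequence: 10 steps (1–4, then 7–12); steps 5 and 6 form the second branch.

**Step 7 (key step).** The 3-silyloxy group makes 9 a vinylogous silyl ester, so the first electrocyclic opening may be slow. Forcing the temperature invites 1,3-shift of silicon from oxygen to carbon in 14 (isomerization to a silylketene), hydrolytic loss of the enol silyl group of 9, and diversion of the vinylketene by dimerization or by acylation of the product phenol. The fallback sets out from 9 and 14 and returns at 19. The vinylketene is generated photochemically, not thermally: irradiation (about 300 nm) of 9 with 14 at room temperature triggers the known photochemical ring opening of cyclobutenones at a temperature where 14 is stable, and the [2+2] adduct 16 is collected. Adduct 16 is then heated on its own at about 80 °C; its C4 is quaternary and bears a donor vinyl group, so the second opening and the six-electron closure are easier than the first opening. This changes how the reactive intermediate is made and splits the cascade into two isolated stages; it makes no new compound (F0).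

**Step 11.** Carbometalation of an electron-rich 5,7-bis(silyloxy)chromone may be slower than protodeboronation of 26. Face selectivity on this crowded substrate is untested, and over-addition to the product carbonyl is possible. The fallback sets out from 21 and returns at 27; it forms C2 by O1–C2 closure instead. The alkenyl Grignard reagent (E)-2-[4-(tert-butyldimethylsilyloxy)phenyl]ethenylmagnesium bromide F1 (from the bromoalkene and magnesium) is added to 21 to give the diaryl allylic alcohol F2. MnO2 oxidation gives the 2'-hydroxychalcone F3. Its only free phenol then closes ring C by enantioselective intramolecular oxa-Michael addition under a cinchona-derived bifunctional thiourea (the 3,5-bis(trifluoromethyl)phenylthiourea of 9-amino-9-deoxy-epi-quinidine or of 9-amino-9-deoxy-epi-quinine) of the handedness that delivers (2S)-27. Lower selectivity than in step 11 must be expected, because unactivated chalcones cyclize reversibly. Since C2'' is fixed, the C2 epimers are diastereomers and could be enriched by crystallization.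

**Step 8.** Hydroxymethylation at a position flanked by a TIPS ether may be slow, and the intermediate benzylic alkoxide may condense with a second molecule of 19 instead of being oxidized. The fallback sets out from 19 and returns at 21; it uses directed ortho-metalation. MOMCl and i-Pr2NEt give the MOM ether F4. n-BuLi in THF at 0 °C lithiates the only ring C–H, between the acetal and silyl ether oxygens, and DMF gives the MOM-protected aldehyde F5. ZnBr2 with n-PrSH then removes the acetal selectively to give 21. Lateral deprotonation of the prenyl CH2 is the point to watch.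

**Step 1.** Uncatalysed background allenylboration of a small α-branched enal could lower the enantiomeric purity of 4, and the volatile product is easily lost on isolation. The fallback sets out from 1 and returns at 4. Zinc-mediated Barbier propargylation with propargyl bromide gives racemic 2-methylhex-1-en-5-yn-3-ol F6. Sharpless kinetic resolution (Ti(OiPr)4, L-(+)-diisopropyl tartrate, 0.6 equiv t-BuOOH, −20 °C) epoxidizes the (S)-enantiomer to the erythro epoxy alcohol (1S)-1-[(2R)-2-methyloxiran-2-yl]but-3-yn-1-ol F7 and leaves (R)-4. The cost is half of the material.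

**Step 12.** Under buffered fluoride the hindered secondary TBS ether may cleave incompletely. Without the buffer, phenoxide-induced opening and reclosure of ring C would epimerize C2. The fallback sets out from 25 and returns at 28; it removes the alkyl silyl ether before C2 exists. HF·pyridine in THF/pyridine at 0 °C cleaves only the alkyl TBS ether of 25 and gives 6-[(2R)-2-hydroxy-3-methylbut-3-enyl]-8-(3-methylbut-2-enyl)-5,7-bis(triisopropylsilyloxy)-4H-chromen-4-one F8. The conditions of step 11 then give the flavanone F9, which has a free C2'' hydroxyl and three aryl silyl ethers, and brief treatment with TBAF/AcOH at 0 °C gives 28.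

## Further compounds

F0 | step 7 | none | none
F1 | step 11 | (E)-2-[4-(tert-butyldimethylsilyloxy)phenyl]ethenylmagnesium bromide | Br[Mg]/C=C/c1ccc(O[Si](C)(C)C(C)(C)C)cc1
F2 | step 11 | 2-{(E)-1-hydroxy-3-[4-(tert-butyldimethylsilyloxy)phenyl]prop-2-enyl}-6-(3-methylbut-2-enyl)-4-[(2R)-2-(tert-butyldimethylsilyloxy)-3-methylbut-3-enyl]-3,5-bis(triisopropylsilyloxy)phenol (carbinol epimers) | OC(/C=C/c1ccc(O[Si](C)(C)C(C)(C)C)cc1)c1c(O)c(CC=C(C)C)c(O[Si](C(C)C)(C(C)C)C(C)C)c(C[C@@H](O[Si](C)(C)C(C)(C)C)C(C)=C)c1O[Si](C(C)C)(C(C)C)C(C)C
F3 | step 11 | (E)-3-[4-(tert-butyldimethylsilyloxy)phenyl]-1-{2-hydroxy-3-(3-methylbut-2-enyl)-5-[(2R)-2-(tert-butyldimethylsilyloxy)-3-methylbut-3-enyl]-4,6-bis(triisopropylsilyloxy)phenyl}prop-2-en-1-one | O=C(/C=C/c1ccc(O[Si](C)(C)C(C)(C)C)cc1)c1c(O)c(CC=C(C)C)c(O[Si](C(C)C)(C(C)C)C(C)C)c(C[C@@H](O[Si](C)(C)C(C)(C)C)C(C)=C)c1O[Si](C(C)C)(C(C)C)C(C)C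
F4 | step 8 | 1-(methoxymethoxy)-2-(3-methylbut-2-enyl)-4-[(2R)-2-(tert-butyldimethylsilyloxy)-3-methylbut-3-enyl]-3,5-bis(triisopropylsilyloxy)benzene | COCOc1cc(O[Si](C(C)C)(C(C)C)C(C)C)c(C[C@@H](O[Si](C)(C)C(C)(C)C)C(C)=C)c(O[Si](C(C)C)(C(C)C)C(C)C)c1CC=C(C)C
F5 | step 8 | 2-(methoxymethoxy)-3-(3-methylbut-2-enyl)-5-[(2R)-2-(tert-butyldimethylsilyloxy)-3-methylbut-3-enyl]-4,6-bis(triisopropylsilyloxy)benzaldehyde | COCOc1c(C=O)c(O[Si](C(C)C)(C(C)C)C(C)C)c(C[C@@H](O[Si](C)(C)C(C)(C)C)C(C)=C)c(O[Si](C(C)C)(C(C)C)C(C)C)c1CC=C(C)C
F6 | step 1 | racemic 2-methylhex-1-en-5-yn-3-ol | C=C(C)C(O)CC#C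
F7 | step 1 | (1S)-1-[(2R)-2-methyloxiran-2-yl]but-3-yn-1-ol | C[C@@]1(CO1)[C@@H](O)CC#C
F8 | step 12 | 6-[(2R)-2-hydroxy-3-methylbut-3-enyl]-8-(3-methylbut-2-enyl)-5,7-bis(triisopropylsilyloxy)-4H-chromen-4-one | O=c1ccoc2c(CC=C(C)C)c(O[Si](C(C)C)(C(C)C)C(C)C)c(C[C@@H](O)C(C)=C)c(O[Si](C(C)C)(C(C)C)C(C)C)c12
F9 | step 12 | (2S)-2-[4-(tert-butyldimethylsilyloxy)phenyl]-6-[(2R)-2-hydroxy-3-methylbut-3-enyl]-8-(3-methylbut-2-enyl)-5,7-bis(triisopropylsilyloxy)chroman-4-one | C=C(C)[C@H](O)Cc1c(O[Si](C(C)C)(C(C)C)C(C)C)c(CC=C(C)C)c2c(c1O[Si](C(C)C)(C(C)C)C(C)C)C(=O)C[C@@H](c1ccc(O[Si](C)(C)C(C)(C)C)cc1)O2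
A1 | alternative 1 | (2S)-6-[(E)-4-hydroxy-3-methylbut-2-enyl]-5,7-bis(methoxymethoxy)-2-[4-(methoxymethoxy)phenyl]-8-(3-methylbut-2-enyl)chroman-4-one | OC/C(C)=C/Cc1c(OCOC)c(CC=C(C)C)c2c(c1OCOC)C(=O)C[C@@H](c1ccc(OCOC)cc1)O2
A2 | alternative 1 | (2S)-6-{[(2R,3R)-3-(hydroxymethyl)-3-methyloxiran-2-yl]methyl}-5,7-bis(methoxymethoxy)-2-[4-(methoxymethoxy)phenyl]-8-(3-methylbut-2-enyl)chroman-4-one | OC[C@@]1(C)O[C@@H]1Cc1c(OCOC)c(CC=C(C)C)c2c(c1OCOC)C(=O)C[C@@H](c1ccc(OCOC)cc1)O2
A3 | alternative 2 | (3S)-3-{2-bromo-3,5-bis(methoxymethoxy)-4-[(2R)-2-(tert-butyldimethylsilyloxy)-3-methylbut-3-enyl]-6-(3-methylbut-2-enyl)phenoxy}-N-methoxy-3-[4-(methoxymethoxy)phenyl]-N-methylpropanamide | C=C(C)[C@H](O[Si](C)(C)C(C)(C)C)Cc1c(OCOC)c(CC=C(C)C)c(O[C@@H](CC(=O)N(C)OC)c2ccc(OCOC)cc2)c(Br)c1OCOC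
A4 | alternative 2 | (2S)-6-[(2R)-2-(tert-butyldimethylsilyloxy)-3-methylbut-3-enyl]-5,7-bis(methoxymethoxy)-2-[4-(methoxymethoxy)phenyl]-8-(3-methylbut-2-enyl)chroman-4-one | C=C(C)[C@H](O[Si](C)(C)C(C)(C)C)Cc1c(OCOC)c(CC=C(C)C)c2c(c1OCOC)C(=O)C[C@@H](c1ccc(OCOC)cc1)O2
A5 | alternative 3 | 2-hydroxy-4,6-bis(methoxymethoxy)-3-(3-methylbut-2-enyl)-5-[(2R)-2-(tert-butyldimethylsilyloxy)-3-methylbut-3-enyl]benzaldehyde | O=Cc1c(O)c(CC=C(C)C)c(OCOC)c(C[C@@H](O[Si](C)(C)C(C)(C)C)C(C)=C)c1OCOC
A6 | alternative 3 | 6-(methoxymethylidene)-3,5-bis(methoxymethoxy)-2-(3-methylbut-2-enyl)-4-[(2R)-2-(tert-butyldimethylsilyloxy)-3-methylbut-3-enyl]cyclohexa-2,4-dien-1-one | COC=C1C(=O)C(CC=C(C)C)=C(OCOC)C(C[C@@H](O[Si](C)(C)C(C)(C)C)C(C)=C)=C1OCOC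
A7 | alternative 3 | 4-(tert-butyldimethylsilyloxy)styrene | C=Cc1ccc(O[Si](C)(C)C(C)(C)C)cc1
A8 | alternative 3 | (2S,4S)-2-[4-(tert-butyldimethylsilyloxy)phenyl]-4-methoxy-5,7-bis(methoxymethoxy)-6-[(2R)-2-(tert-butyldimethylsilyloxy)-3-methylbut-3-enyl]-8-(3-methylbut-2-enyl)chromane | C=C(C)[C@H](O[Si](C)(C)C(C)(C)C)Cc1c(OCOC)c(CC=C(C)C)c2c(c1OCOC)[C@@H](OC)C[C@@H](c1ccc(O[Si](C)(C)C(C)(C)C)cc1)O2
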